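**Assumption:** 4-methoxyresorcinol, phloroglucinol and (S)-3-butyn-2-ol (made from (S)-lactate) are purchasable. DIPEA, imidazole, Pd/Cu catalysts, BuLi, Red-Al, OsO4 and similar reagents that leave no atoms are not numbered.

## Retrosynthesis
1. Kushenol V comes from global MOM removal of a protected (2S)-flavanone. The C-ring is closed last, by intramolecular Mitsunobu etherification with inversion of an (R)-benzylic β-hydroxy aryl ketone.
2. That ketone comes from a lithiated, prenylated A-ring arene plus the (R)-β-hydroxy dimethylamide. The amide comes from the propenyl-bearing Claisen amide by oxidative cleavage, then Baeyer–Villiger (benzylic carbon migrates with retention).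
3. Key step: Eschenmoser–Claisen [3,3]-sigmatropic rearrangement of the (S,E)-4-aryl-but-3-en-2-ol. It forms the C2–C3 bond and transfers the carbinol chirality to C2. The alcohol is built from (S)-3-butyn-2-ol by Sonogashira coupling and Red-Al reduction.
4. Ring order: B-ring arene, then C2–C3 bond (Claisen), then A-ring acylation, then the pyranone ring (C-ring).

## Route

**Step 1**
Reactants: 1 (4-methoxyresorcinol), 2 (MOMCl)
Product: 3, 1,3-bis(MOMO)-4-methoxybenzene
Conditions: MOMCl (2.2 equiv), DIPEA, CH2Cl2, 0 °C to rt
Reagents that add atoms: MOMCl, ClCOC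
Why: Standard O-alkoxymethylation of both phenols gives acid-labile protection that survives the later organometallic, reductive and oxidative steps.

**Step 2**
Reactants: 3, 4 (NIS)
Product: 5, 1-iodo-2,4-bis(MOMO)-5-methoxybenzene
Conditions: NIS, MeCN, 0 °C
Reagents that add atoms: N-iodosuccinimide, O=C1CCC(=O)N1I
Why: Electrophilic aromatic iodination goes to the one ring position that is ortho to one OMOM and para to the other, which is the carbon that must carry C2.

**Step 3**
Reactants: 5, 6 ((S)-but-3-yn-2-ol)
Product: 7, (S)-4-aryl-but-3-yn-2-ol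
Conditions: Pd(PPh3)2Cl2 (cat.), CuI, Et3N, THF, rt
Reagents that add atoms: none
Why: Sonogashira coupling joins the B-ring to the pool-derived alkyne, and the sp3 carbinol stereocenter is untouched.

**Step 4**
Reactants: 7
Product: 8, (S,E)-4-aryl-but-3-en-2-ol
Conditions: Red-Al, THF, 0 °C to rt
Reagents that add atoms: none
Why: Red-Al trans-hydroalumination of the propargylic alcohol gives the E-allylic alcohol, which sets up the chair transition state; the carbinol is unchanged.

**Step 5 (key step)**
Reactants: 8, 9 (DMA-DMA)
Product: 10, (S,E)-N,N-dimethyl-3-aryl-hex-4-enamide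
Conditions: DMA-DMA (4 equiv), xylene, 140 °C, sealed tube
Reagents that add atoms: N,N-dimethylacetamide dimethyl acetal, CN(C)C(C)(OC)OC
Why: The Eschenmoser–Claisen [3,3]-rearrangement goes through a chair transition state with the E-alkene aryl group and the Me on the carbinol carbon both equatorial, so the (S)-carbinol gives the (S)-benzylic C2 (C3 of the hexenamide). It runs under neutral conditions, which avoids ionising the electron-rich cinnamyl alcohol.

**Step 6**
Reactants: 10, 11 (NaIO4)
Product: 12, (R)-3-aryl-4-oxo... i.e. N,N-dimethyl-3-aryl-3-formylpropanamide (α-aryl aldehyde)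
Conditions: OsO4 (2 mol%), NaIO4 (4 equiv), 2,6-lutidine, dioxane/H2O, rt; crude aldehyde used at once
Reagents that add atoms: sodium periodate, [Na+].[O-]I(=O)(=O)=O
Why: Lemieux–Johnson cleavage converts the propenyl group to CHO without touching the arene, and the spatial arrangement is unchanged (the descriptor changes only because CIP priorities change).

**Step 7**
Reactants: 12, 13 (mCPBA)
Product: 14, formate ester of the (R)-benzylic alcohol
Conditions: mCPBA (1.5 equiv), NaHCO3, CH2Cl2, 0 °C
Reagents that add atoms: mCPBA, OOC(=O)c1cccc(Cl)c1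
Why: In the Baeyer–Villiger (Criegee) rearrangement the electron-rich secondary benzylic carbon migrates in preference to H with retention, which converts C–CHO into C–O–CHO at the existing stereocenter.

**Step 8**
Reactants: 14
Product: 15, (R)-3-aryl-3-hydroxy-N,N-dimethylpropanamide
Conditions: K2CO3 (cat.), MeOH, 0 °C
Reagents that add atoms: none
Why: Mild methanolysis removes the formate; the amide α-protons are poorly acidic, so β-elimination is suppressed and C2 is not disturbed.

**Step 9**
Reactants: 16 (phloroglucinol), 17 (TIPSCl)
Product: 18, 5-(TIPSO)benzene-1,3-diol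
Conditions: TIPSCl (1.0 equiv), imidazole, DMF, 0 °C (statistical mono-silylation, then separation)
Reagents that add atoms: TIPSCl, CC(C)[Si](Cl)(C(C)C)C(C)C
Why: This gives a phenol protected differently from the others, so the ring-closing oxygen (C8a–O) can be unmasked selectively later.

**Step 10**
Reactants: 18, 2 (MOMCl)
Product: 19, 1,3-bis(MOMO)-5-(TIPSO)benzene
Conditions: MOMCl (2.2 equiv), DIPEA, CH2Cl2, 0 °C to rt
Reagents that add atoms: MOMCl, ClCOC
Why: Both remaining phenols are protected as acid-labile MOM ethers, which also act as ortho-directing groups.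

**Step 11**
Reactants: 19, 20 (prenyl bromide)
Product: 21, 2-prenyl-1,3-bis(MOMO)-5-(TIPSO)benzene
Conditions: n-BuLi, THF, −78 to 0 °C; then CuBr·SMe2 (cat.), prenyl bromide, −78 °C to rt
Reagents that add atoms: prenyl bromide, CC(C)=CCBr
Why: Directed ortho-lithiation goes between the two OMOM groups (the site next to the bulky OTIPS is disfavoured), and Cu-catalysed SN2 alkylation installs the prenyl group at the future C6.

**Step 12**
Reactants: 21, 15
Product: 22, (R)-β-hydroxy aryl ketone
Conditions: 21 (3 equiv) with n-BuLi (3 equiv), THF, 0 °C, 2 h; then 15 (1 equiv), −78 °C to 0 °C; aqueous NH4Cl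
Reagents that add atoms: none
Why: A second directed lithiation, now between OMOM and OTIPS, gives the aryl anion that acylates the tertiary amide via a stable tetrahedral intermediate. The first equivalent deprotonates the OH, and the stereocenter is not touched.

**Step 13**
Reactants: 22
Product: 23, phenol (C8a–OH free, all MOM retained)
Conditions: TBAF/AcOH (1:1), THF, 0 °C
Reagents that add atoms: none
Why: Fluoride cleaves the aryl TIPS ether, and buffering with AcOH prevents retro-aldol and E1cB elimination of the β-hydroxy ketone.

**Step 14**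
Reactants: 23
Product: 24, protected (2S)-flavanone
Conditions: PPh3, DIAD, THF, 0 °C to rt
Reagents that add atoms: none
Why: Intramolecular Mitsunobu etherification by the acidic, chelated phenol displaces the activated benzylic (R)-alcohol with clean inversion, forming the C-ring and giving (2S).

**Step 15**
Reactants: 24
Product: 25, Kushenol V
Conditions: 3 M HCl, MeOH/THF (1:1), 40 °C
Reagents that add atoms: none
Why: Acidolysis of the four MOM ethers gives the polyphenol; the prenyl group and the benzylic C2 stereocenter are stable to these mild conditions.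

## Compound list
1 | 4-methoxyresorcinol | COc1ccc(O)cc1O | starting material
2 | MOMCl | ClCOC | starting material (reagent)
3 | 1,3-bis(MOMO)-4-methoxybenzene | COc1ccc(OCOC)cc1OCOC | intermediate
4 | N-iodosuccinimide | O=C1CCC(=O)N1I | starting material (reagent)
5 | 1-iodo-2,4-bis(MOMO)-5-methoxybenzene | COc1cc(I)c(OCOC)cc1OCOC | intermediate
6 | (S)-but-3-yn-2-ol | C[C@H](O)C#C | starting material
7 | (S)-4-aryl-but-3-yn-2-ol | C[C@H](O)C#Cc1cc(OC)c(OCOC)cc1OCOC | intermediate
8 | (S,E)-4-aryl-but-3-en-2-ol | C[C@H](O)/C=C/c1cc(OC)c(OCOC)cc1OCOC | intermediate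
9 | N,N-dimethylacetamide dimethyl acetal | CN(C)C(C)(OC)OC | starting material (reagent)
10 | (S,E)-N,N-dimethyl-3-aryl-hex-4-enamide | CN(C)C(=O)C[C@@H](/C=C/C)c1cc(OC)c(OCOC)cc1OCOC | intermediate
11 | sodium periodate | [Na+].[O-]I(=O)(=O)=O | starting material (reagent)
12 | 3-aryl-3-formyl-N,N-dimethylpropanamide | CN(C)C(=O)C[C@@H](C=O)c1cc(OC)c(OCOC)cc1OCOC | intermediate
13 | mCPBA | OOC(=O)c1cccc(Cl)c1 | starting material (reagent)
14 | formate of (R)-3-aryl-3-hydroxypropanamide | CN(C)C(=O)C[C@@H](OC=O)c1cc(OC)c(OCOC)cc1OCOC | intermediate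
15 | (R)-3-aryl-3-hydroxy-N,N-dimethylpropanamide | CN(C)C(=O)C[C@@H](O)c1cc(OC)c(OCOC)cc1OCOC | intermediate
16 | phloroglucinol | Oc1cc(O)cc(O)c1 | starting material
17 | TIPSCl | CC(C)[Si](Cl)(C(C)C)C(C)C | starting material (reagent)
18 | 5-(TIPSO)resorcinol | Oc1cc(O)cc(O[Si](C(C)C)(C(C)C)C(C)C)c1 | intermediate
19 | 1,3-bis(MOMO)-5-(TIPSO)benzene | COCOc1cc(OCOC)cc(O[Si](C(C)C)(C(C)C)C(C)C)c1 | intermediate
20 | prenyl bromide | CC(C)=CCBr | starting material (reagent)
21 | 2-prenyl-1,3-bis(MOMO)-5-(TIPSO)benzene | COCOc1cc(O[Si](C(C)C)(C(C)C)C(C)C)cc(OCOC)c1CC=C(C)C | intermediate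
22 | (R)-β-hydroxy aryl ketone (TIPS, MOM protected) | COCOc1cc(O[Si](C(C)C)(C(C)C)C(C)C)c(C(=O)C[C@@H](O)c2cc(OC)c(OCOC)cc2OCOC)c(OCOC)c1CC=C(C)C | intermediate
23 | phenol from TIPS removal | COCOc1cc(O)c(C(=O)C[C@@H](O)c2cc(OC)c(OCOC)cc2OCOC)c(OCOC)c1CC=C(C)C | intermediate
24 | tetra-MOM-protected (2S)-flavanone | COCOc1cc2c(c(OCOC)c1CC=C(C)C)C(=O)C[C@H](O2)c3cc(OC)c(OCOC)cc3OCOC | intermediate
25 | Kushenol V | COc1cc([C@@H]2CC(=O)c3c(cc(O)c(CC=C(C)C)c3O)O2)c(O)cc1O | target

## Summary
Total steps: 15. Longest linear sequence: 12 (steps 1–8, then 12–15).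

Three steps most likely to fail:
1. **Step 14 (Mitsunobu).** The 2,4-dioxygenated B-ring makes the benzylic cation very stable, so racemisation or E1cB elimination to the chalcone is possible.
   - Fallback: close the ring with retention instead. Put fluorine at C8a in place of OTIPS, cyclise the alkoxide onto the ortho-acyl aryl fluoride by intramolecular SNAr (no bond to C2 is broken), and start from (R)-3-butyn-2-ol.
2. **Steps 6–7 (aldehyde, then Baeyer–Villiger).** The α-aryl aldehyde is epimerisable, and the electron-rich arene can be oxidised.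
   - Fallback: re-route the Claisen through a β-methyl allylic alcohol from (S)-lactate, so that cleavage gives a methyl ketone whose Baeyer–Villiger product is an acetate, avoiding the aldehyde.
3. **Step 12 (hindered aryllithium + amide).** Prenyl benzylic deprotonation competes with ring lithiation, and addition to the hindered amide can stall.
   - Fallback: drop the organolithium and build the ketone by BF3-mediated Fries or Houben–Hoesch acylation of 2-prenylphloroglucinol with the TBS-protected acid derived from 15.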